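(All constants are those of an exercise; the result is computed.)

I decide to follow one molecule of E at its fork, not the clock.

| setting | Saturday's | Wednesday's | Sunday's | Friday's |
|---|---|---|---|---|
| J | 0.24 M | 0.24 M | 0.24 M | 0.24 M (fed, over 10 min) |
| E | 0.480 M (fed, over 10 min) | 0.480 M (in portions, 5, over 10 min) | 0.480 M | 0.480 M |
| time | 25 min | 25 min | 25 min | 25 min |
| remark | all else is in the flask from the start; the feed brings no volume worth counting | first portion at the start, last at 10 min | everything together at the start | all else is in the flask from the start; the feed brings no volume worth counting |

    J + E → Q + G (k1 = 0.0146 M⁻¹ s⁻¹)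
    G + E → Q + L (k2 = 0.108 M⁻¹ s⁻¹)
    E → D (k3 = 0.00485 s⁻¹)
    2 E → E2 (k4 = 0.0294 M⁻¹ s⁻¹)

- a step written with two of one species runs at k times the square of its concentration and takes two of it each time
- run time (Saturday's): 25 min

* the flask that comes out highest in share of G in G plus L, or "all alike" when all lie within 1.5 percentage points (Saturday's / Wednesday's / Sunday's / Friday's / all alike)
* share of G in G plus L at the end, Saturday's
* share of G in G plus L at the end, Wednesday's
* share of G in G plus L at the end, Sunday's
* share of G in G plus L at the end, Friday's

An E that meets J makes G, and an E that meets G makes L. The odds of the second over the first are s[G]/[J], where s is the selectivity factor, the ratio of the constant of step G + E to that of step J + E, 7.40.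

In Saturday's, Wednesday's and Sunday's, J stands from the start and sees the same E as G. So in these three flasks [G] follows [J] along one curve, however E goes in. It peaks where the odds reach one, with 73.1% of J left and 9.89% of the J charged as G, a share of 36.8%.

Now I turn the question round. What would let these flasks beat Friday's, where J is fed into E? My own answer is that in Friday's E would have to outlast the feed of 10 min, so that it keeps meeting thin J. But its half-life as charged is 0.591 min by the step to E2 and 2.38 min by the step to D, both shorter than the feed. Its first-order loss, 0.00485 s⁻¹, also beats 0.00350 s⁻¹, its loss to the whole charge of J. So I expect Friday's to end below even odds and to come out highest. I commit to that, not to figures.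

The forecast says Friday's, with 20.5%, 22%, 32% and 58% for Saturday's, Wednesday's, Sunday's and Friday's, because “late-fed J meets little remaining E”.

| Flask | Share of G | s[G]/[J] at the end |
|---|---|---|
| Saturday's | 20.7% | 1.12 |
| Wednesday's | 21.3% | 1.12 |
| Sunday's | 34.7% | 1.02 |
| Friday's | 57.9% | 0.290 |

The highest is Friday's. In Friday's, at 0.320 min, E goes to E2 3.5 times as fast as to D, and the step to E2 has 99.7% of its turnover up to the asked time behind it after 5.00 min, well inside the feed. At the end of the feed, Friday's holds E at 0.255% of its charge and J at 93.8% of the J charged. A neighbour of Friday's with 0.12 M of E ends at a share of 73.0%, with s[G]/[J] at 0.213.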